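**Retrosynthetic overview**

1. The enyne is cut at its C(sp)–C(sp2) bond: Sonogashira coupling of a 1,2-dioxane carrying a pent-4-ynyl chain with an (E)-1-iodoalkene whose far alkyne is silylated (three steps from dec-9-yn-1-ol); desilylation ends the route.
2. Methyl ketal and methyl ester are made together from a cyclic peroxy hemiketal carboxylic acid in acidic methanol (axial OMe by equilibration).
3. Key disconnection, forming the only ring: both C–O bonds of the peroxide, O2–C3 by addition of H2O2 to a ketone and O1–C6 by opening an (R)-4-alkyl oxetan-2-one at its alkyl carbon with inversion.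
4. The keto β-lactone comes from 4-oxonon-8-ynal and ketene (alkaloid-catalysed [2+2]); the keto aldehyde from the Weinreb amide of hex-5-ynoic acid and a dioxolane-masked 3-oxopropyl Grignard reagent.
5. Feature used (ring numbered O1, O2, C3 ketal carbon, C4, C5, C6): C6 bears O1 and the CH2CO2Me arm, i.e. O–CH–CH2–C=O, the pattern left when a 4-substituted oxetan-2-one is opened at its alkyl carbon; C3 lies two CH2 groups from C6, so a hydroperoxide on C3 reaches C6 in a six-membered closure. (In compound names the arm-bearing carbon is position 3 and the ketal carbon position 6.)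

Key step: step 5

Assumption: O-trimethylsilylquinidine is taken to give the (R)-4-alkyl oxetan-2-one (the quinine-derived catalyst giving the (S) series); if the sense proves opposite, O-trimethylsilylquinine is used in the same way. The Grignard reagent is taken as its commercial THF solution.

**Route**

Step 1
Reactants: 1 hex-5-ynoic acid
Product: 2 N-methoxy-N-methylhex-5-ynamide
Conditions: 1,1'-carbonyldiimidazole, CH2Cl2, rt; then MeNH(OMe)·HCl, rt
Reagents that add atoms: N,O-dimethylhydroxylamine hydrochloride, CNOC.Cl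
Why: amide coupling through the acyl imidazolide (formed with loss of CO2) gives the Weinreb amide, and the terminal alkyne is inert to these conditions.

Step 2
Reactants: 2 N-methoxy-N-methylhex-5-ynamide; 3 [2-(1,3-dioxolan-2-yl)ethyl]magnesium bromide
Product: 4 1-(1,3-dioxolan-2-yl)oct-7-yn-3-one
Conditions: 3 (2.2 equiv), THF, −10 → 0 °C; aq. NH4Cl
Reagents that add atoms: none
Why: Weinreb ketone synthesis, in which the magnesium-chelated tetrahedral adduct resists a second addition and gives the ketone only on quench, while the excess reagent covers any metalation of the alkyne C–H, which is restored on protonation.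

Step 3
Reactants: 4 1-(1,3-dioxolan-2-yl)oct-7-yn-3-one
Product: 5 4-oxonon-8-ynal
Conditions: 1 M HCl (aq), THF, rt
Reagents that add atoms: water, O
Why: acid hydrolysis of the dioxolane acetal frees the aldehyde under conditions too mild for aldol cyclisation or furan formation of the 1,4-keto aldehyde, which is used at once.

Step 4
Reactants: 5 4-oxonon-8-ynal; 6 acetyl chloride
Product: 8 (R)-4-(3-oxooct-7-yn-1-yl)oxetan-2-one, via ketene 7 (not isolated)
Conditions: 6 (2.5 equiv), iPr2NEt, O-trimethylsilylquinidine (10 mol%), LiClO4 (0.5 equiv), CH2Cl2/Et2O, −78 °C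
Reagents that add atoms: none
Why: catalytic asymmetric ketene–aldehyde [2+2] cycloaddition (acyl halide–aldehyde cyclocondensation), in which the alkaloid-bound ammonium enolate adds to the lithium-activated aldehyde and lactonises, the alkaloid fixing the aldehyde face attacked and hence the (R) centre, while the much less electrophilic ketone is left alone.

Step 5
Reactants: 8 (R)-4-(3-oxooct-7-yn-1-yl)oxetan-2-one
Product: 11 2-[(3S,6R)-6-hydroxy-6-(pent-4-yn-1-yl)-1,2-dioxan-3-yl]acetic acid, via geminal bis-hydroperoxide 9 (not isolated), via hydroperoxy dioxane acid 10 (not isolated)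
Conditions: anhydrous H2O2 in Et2O (6 equiv), Me3SiOTf (0.2 equiv), Et2O, −40 → 0 °C (dilute); water wash; then Me2S, CH2Cl2, 0 °C
Reagents that add atoms: hydrogen peroxide, OO
Why: Proposed new method: the strong acid released from Me3SiOTf and H2O2 first converts the ketone, through its perhydrate, into the geminal bis-hydroperoxide 9, so that no carbonyl or hydroxyl oxygen is left to close a five-membered ether, and one OOH group then attacks the alkyl carbon of the carbonyl-activated lactone from the rear, with carboxylate as leaving group and release of four-ring strain, to give 10. The closest known reaction types are SN2 alkyl–oxygen openings of enantioenriched 4-alkyl oxetan-2-ones by azide, thiolate and cuprate nucleophiles, the inverting attack of neutral water on 4-methyloxetan-2-one, and Lewis-acid openings of oxetanes by H2O2 or tethered hydroperoxides. The 1,2-dioxane closes in the 6-exo-tet mode (O–O–C(ketal)–CH2–CH2–CH), whereas attack of the same oxygen at the acyl carbon would need an eight-membered ring. The CH stereocentre bearing the acetic acid arm is set by inversion of the (R) lactone carbon and should come out S; the peroxyketal carbon forms without control and is settled by equilibration in step 6. The step needs alkyl–oxygen over acyl–oxygen cleavage and a clean SN2 course, which the tether, the unactivated secondary carbon (no ionisation pathway) and the low temperature should secure. Me2S then reduces the exocyclic hydroperoxide but not the dialkyl peroxide ring to give hemiketal 11, and any 10 that survives converges with 11 in step 6.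

Step 6
Reactants: 11 2-[(3S,6R)-6-hydroxy-6-(pent-4-yn-1-yl)-1,2-dioxan-3-yl]acetic acid
Product: 12 methyl 2-[(3S,6R)-6-methoxy-6-(pent-4-yn-1-yl)-1,2-dioxan-3-yl]acetate
Conditions: HCl (1.25 M in MeOH), rt
Reagents that add atoms: methanol, CO
Why: Fischer esterification runs alongside acid-catalysed exchange at the ketal carbon through the ring peroxycarbenium ion, which under thermodynamic control places OMe axial (anomeric effect) and both carbon substituents equatorial, i.e. the (R) ketal centre with OMe cis to the acetate arm.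

Step 7
Reactants: 13 dec-9-yn-1-ol
Product: 15 10-(trimethylsilyl)dec-9-yn-1-ol, via bis-silylated ether 14 (not isolated)
Conditions: n-BuLi (2.1 equiv), THF, −78 °C; Me3SiCl (2.2 equiv), → rt; then 1 M HCl (aq)
Reagents that add atoms: chlorotrimethylsilane, C[Si](C)(C)Cl
Why: the alkoxide–acetylide dianion is silylated at O and C (alkyne C-silylation), and dilute acid on work-up hydrolyses only the labile O–Si bond.

Step 8
Reactants: 15 10-(trimethylsilyl)dec-9-yn-1-ol
Product: 16 10-(trimethylsilyl)dec-9-ynal
Conditions: TEMPO (10 mol%), PhI(OAc)2 (1.1 equiv), CH2Cl2, rt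
Reagents that add atoms: none
Why: oxoammonium-mediated oxidation of the primary alcohol stops at the aldehyde and leaves the silyl alkyne untouched.

Step 9
Reactants: 16 10-(trimethylsilyl)dec-9-ynal
Product: 17 (E)-(11-iodoundec-10-en-1-yn-1-yl)trimethylsilane
Conditions: CrCl2 (6 equiv), CHI3 (2 equiv), THF/1,4-dioxane, 0 °C → rt
Reagents that add atoms: iodoform, IC(I)I
Why: Takai olefination, in which the geminal dichromium species from iodoform adds to the aldehyde and eliminates to the one-carbon-homologated iodoalkene with the (E) geometry favoured.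

Step 10
Reactants: 12 methyl 2-[(3S,6R)-6-methoxy-6-(pent-4-yn-1-yl)-1,2-dioxan-3-yl]acetate; 17 (E)-(11-iodoundec-10-en-1-yn-1-yl)trimethylsilane
Product: 18 methyl 2-[(3S,6R)-6-methoxy-6-[(6E)-16-(trimethylsilyl)hexadec-6-ene-4,15-diyn-1-yl]-1,2-dioxan-3-yl]acetate
Conditions: Pd(PPh3)4 (5 mol%), CuI (10 mol%), Et3N, THF, rt, degassed
Reagents that add atoms: none
Why: Sonogashira coupling joins the terminal alkyne to the iodoalkene with retention of the (E) geometry at room temperature, where the dialkyl peroxy ketal is expected to persist, and the silylated alkyne of 17 cannot compete.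

Step 11
Reactants: 18 methyl 2-[(3S,6R)-6-methoxy-6-[(6E)-16-(trimethylsilyl)hexadec-6-ene-4,15-diyn-1-yl]-1,2-dioxan-3-yl]acetate
Product: 19 methyl 2-[(3S,6R)-6-[(6E)-hexadec-6-ene-4,15-diyn-1-yl]-6-methoxy-1,2-dioxan-3-yl]acetate
Conditions: K2CO3 (0.2 equiv), MeOH, 0 °C
Reagents that add atoms: none
Why: methoxide-mediated protodesilylation of the alkynylsilane, in which ester exchange with the solvent is degenerate for a methyl ester and the brief, cold, weakly basic conditions should not trigger β-elimination of the peroxide.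

**Compound list**

1 | hex-5-ynoic acid | C#CCCCC(=O)O | starting material
2 | N-methoxy-N-methylhex-5-ynamide | C#CCCCC(=O)N(C)OC | intermediate
3 | [2-(1,3-dioxolan-2-yl)ethyl]magnesium bromide | Br[Mg]CCC1OCCO1 | starting material
4 | 1-(1,3-dioxolan-2-yl)oct-7-yn-3-one | C#CCCCC(=O)CCC1OCCO1 | intermediate
5 | 4-oxonon-8-ynal | C#CCCCC(=O)CCC=O | intermediate
6 | acetyl chloride | CC(=O)Cl | starting material
7 | ketene | C=C=O | intermediate (not isolated)
8 | (R)-4-(3-oxooct-7-yn-1-yl)oxetan-2-one | C#CCCCC(=O)CC[C@@H]1CC(=O)O1 | intermediate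
9 | (R)-4-(3,3-dihydroperoxyoct-7-yn-1-yl)oxetan-2-one | C#CCCCC(OO)(OO)CC[C@@H]1CC(=O)O1 | intermediate (not isolated)
10 | 2-[(3S)-6-hydroperoxy-6-(pent-4-yn-1-yl)-1,2-dioxan-3-yl]acetic acid (either epimer at the peroxyketal carbon) | C#CCCCC1(OO)CC[C@@H](CC(=O)O)OO1 | intermediate (not isolated)
11 | 2-[(3S,6R)-6-hydroxy-6-(pent-4-yn-1-yl)-1,2-dioxan-3-yl]acetic acid (hemiketal epimers interconvert) | C#CCCC[C@]1(O)CC[C@@H](CC(=O)O)OO1 | intermediate
12 | methyl 2-[(3S,6R)-6-methoxy-6-(pent-4-yn-1-yl)-1,2-dioxan-3-yl]acetate | C#CCCC[C@]1(OC)CC[C@@H](CC(=O)OC)OO1 | intermediate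
13 | dec-9-yn-1-ol | C#CCCCCCCCCO | starting material
14 | trimethyl{[10-(trimethylsilyl)dec-9-yn-1-yl]oxy}silane | C[Si](C)(C)C#CCCCCCCCCO[Si](C)(C)C | intermediate (not isolated)
15 | 10-(trimethylsilyl)dec-9-yn-1-ol | C[Si](C)(C)C#CCCCCCCCCO | intermediate
16 | 10-(trimethylsilyl)dec-9-ynal | C[Si](C)(C)C#CCCCCCCCC=O | intermediate
17 | (E)-(11-iodoundec-10-en-1-yn-1-yl)trimethylsilane | C[Si](C)(C)C#CCCCCCCC/C=C/I | intermediate
18 | methyl 2-[(3S,6R)-6-methoxy-6-[(6E)-16-(trimethylsilyl)hexadec-6-ene-4,15-diyn-1-yl]-1,2-dioxan-3-yl]acetate | C[Si](C)(C)C#CCCCCCCC/C=C/C#CCCC[C@]1(OC)CC[C@@H](CC(=O)OC)OO1 | intermediate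
19 | methyl 2-[(3S,6R)-6-[(6E)-hexadec-6-ene-4,15-diyn-1-yl]-6-methoxy-1,2-dioxan-3-yl]acetate | C#CCCCCCCC/C=C/C#CCCC[C@]1(OC)CC[C@@H](CC(=O)OC)OO1 | target

**Step count and risks**

Total: 11 steps. Longest linear sequence: 8 steps (steps 1–6, 10, 11).

Steps most likely to fail:

1. Step 5 (carries the label). H2O2 may open the lactone at the acyl carbon to a peracid. The ketone oxygen may close a tetrahydrofuran before perhydrolysis is complete. The Me2S finish may over-reduce ring-opened hemiketal.
Fallback by known chemistry, setting out from 5 and returning at 12: aldehyde-selective Wittig reaction with Ph3P=CHCO2Me would give methyl (E)-6-oxoundec-2-en-10-ynoate F1. Ketalisation (HC(OMe)3, MeOH, TsOH) would give methyl (E)-6,6-dimethoxyundec-2-en-10-ynoate F2. Exchange with urea–H2O2 under Sc(OTf)3 catalysis in MeOH would give methyl (E)-6-hydroperoxy-6-methoxyundec-2-en-10-ynoate F3. Et2NH in CF3CH2OH would close the ring by intramolecular conjugate addition of the hydroperoxide to the enoate, and HCl/MeOH would equilibrate the ketal carbon to racemic methyl 2-[6-methoxy-6-(pent-4-yn-1-yl)-1,2-dioxan-3-yl]acetate F4 with the relative configuration of 12. Preparative chromatography on a chiral stationary phase would then give 12.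

2. Step 4. The γ-keto aldehyde may enolise and self-condense under the amine base, ketene may acylate the ketone enol, or lithium chelation by the keto aldehyde may open a poorly selective background pathway, lowering yield or enantiomeric purity.
Fallback, setting out from 2 and returning at 8, with the ketone carried as a ketal and the aldehyde made by alkene cleavage: 2 with but-3-enylmagnesium bromide would give dec-1-en-9-yn-5-one F5. Ethylene glycol/TsOH would give 2-(but-3-en-1-yl)-2-(pent-4-yn-1-yl)-1,3-dioxolane F6. OsO4 (cat.)/NaIO4/2,6-lutidine would cleave the alkene to 3-[2-(pent-4-yn-1-yl)-1,3-dioxolan-2-yl]propanal F7. The cycloaddition of step 4 on this plain aliphatic aldehyde would give (R)-4-{2-[2-(pent-4-yn-1-yl)-1,3-dioxolan-2-yl]ethyl}oxetan-2-one F8. Brief treatment with dilute aqueous HCl in THF at 0 °C would remove the ketal to give 8.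

3. Step 10. Zerovalent palladium, triphenylphosphine or the copper acetylide medium may reduce the O–O bond, or the amine may fragment the β-peroxy ester.
Fallback, setting out from 8 (with 17) and returning at 18, with the coupling moved in front of peroxide formation: Sonogashira coupling of 8 with 17 (iPr2NEt as base to spare the lactone) would give (R)-4-[(9E)-3-oxo-19-(trimethylsilyl)nonadec-9-ene-7,18-diyn-1-yl]oxetan-2-one F9. The conditions of step 5 would take it through (R)-4-[(9E)-3,3-dihydroperoxy-19-(trimethylsilyl)nonadec-9-ene-7,18-diyn-1-yl]oxetan-2-one F10 and 2-[(3S)-6-hydroperoxy-6-[(6E)-16-(trimethylsilyl)hexadec-6-ene-4,15-diyn-1-yl]-1,2-dioxan-3-yl]acetic acid F11 to 2-[(3S,6R)-6-hydroxy-6-[(6E)-16-(trimethylsilyl)hexadec-6-ene-4,15-diyn-1-yl]-1,2-dioxan-3-yl]acetic acid F12. The conditions of step 6 would then give 18.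

**Further compounds**

F1 | step 5 | methyl (E)-6-oxoundec-2-en-10-ynoate | C#CCCCC(=O)CC/C=C/C(=O)OC
F2 | step 5 | methyl (E)-6,6-dimethoxyundec-2-en-10-ynoate | C#CCCCC(OC)(OC)CC/C=C/C(=O)OC
F3 | step 5 | methyl (E)-6-hydroperoxy-6-methoxyundec-2-en-10-ynoate | C#CCCCC(OC)(OO)CC/C=C/C(=O)OC
F4 | step 5 | racemic methyl 2-[6-methoxy-6-(pent-4-yn-1-yl)-1,2-dioxan-3-yl]acetate (relative configuration as in 12) | C#CCCCC1(OC)CCC(CC(=O)OC)OO1
F5 | step 4 | dec-1-en-9-yn-5-one | C#CCCCC(=O)CCC=C
F6 | step 4 | 2-(but-3-en-1-yl)-2-(pent-4-yn-1-yl)-1,3-dioxolane | C#CCCCC1(CCC=C)OCCO1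
F7 | step 4 | 3-[2-(pent-4-yn-1-yl)-1,3-dioxolan-2-yl]propanal | C#CCCCC1(CCC=O)OCCO1
F8 | step 4 | (R)-4-{2-[2-(pent-4-yn-1-yl)-1,3-dioxolan-2-yl]ethyl}oxetan-2-one | C#CCCCC1(CC[C@@H]2CC(=O)O2)OCCO1
F9 | step 10 | (R)-4-[(9E)-3-oxo-19-(trimethylsilyl)nonadec-9-ene-7,18-diyn-1-yl]oxetan-2-one | C[Si](C)(C)C#CCCCCCCC/C=C/C#CCCCC(=O)CC[C@@H]1CC(=O)O1
F10 | step 10 | (R)-4-[(9E)-3,3-dihydroperoxy-19-(trimethylsilyl)nonadec-9-ene-7,18-diyn-1-yl]oxetan-2-one | C[Si](C)(C)C#CCCCCCCC/C=C/C#CCCCC(OO)(OO)CC[C@@H]1CC(=O)O1
F11 | step 10 | 2-[(3S)-6-hydroperoxy-6-[(6E)-16-(trimethylsilyl)hexadec-6-ene-4,15-diyn-1-yl]-1,2-dioxan-3-yl]acetic acid | C[Si](C)(C)C#CCCCCCCC/C=C/C#CCCCC1(OO)CC[C@@H](CC(=O)O)OO1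
F12 | step 10 | 2-[(3S,6R)-6-hydroxy-6-[(6E)-16-(trimethylsilyl)hexadec-6-ene-4,15-diyn-1-yl]-1,2-dioxan-3-yl]acetic acid | C[Si](C)(C)C#CCCCCCCC/C=C/C#CCCC[C@]1(O)CC[C@@H](CC(=O)O)OO1
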